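The key step exploits the 1,4-relation between the alkylidene carbon C1′ and the bromine-bearing C4′ across the gem-dimethyl carbon C3′ of ring A (the cyclohexylidene): C6′–C1′–C2′–C3′(Me)2 is the skeleton of mesityl oxide and C5′–C4′ that of a vinyl sulfone, so one double Michael annulation forms C5′–C6′ and C3′–C4′. The sulfone becomes the C4′ ketone, the (R)-alcohol and finally the inverted bromide. Ring C of the hydrindane arises from an enantiospecific bromonium cyclization onto a β-keto ester. After Julia–Kocienski union, an intramolecular carbonyl-ene reaction closes ring B and converts the C1′ stereocentre into the E alkene geometry.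

Key step: step 1

Atom labels: the carbons of ring A carry primed locants: C1′ (alkylidene carbon), C2′ (CH2), C3′ (CMe2), C4′ (CHBr), C5′, C6′. Hydrindane atoms carry unprimed indene locants: C1 (CH with the side chain), C2 (CHOH), C3 (CH2), C3a (C–CH3), C4 (CHBr), C5, C6, C7 (C(CH3)OH), C7a (CH). Ring B is the cyclopentane, ring C the cyclohexane of the hydrindane.

Assumption: the sulfone annulation product is carried as a racemate and the derived enol ethers as E/Z mixtures, because that stereocentre and that geometry are erased in steps 3 and 5.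

Step 1
Reactants: 1 mesityl oxide (4-methylpent-3-en-2-one); 2 phenyl vinyl sulfone
Product: 6 3,3-dimethyl-4-(phenylsulfonyl)cyclohexan-1-one (racemic), via lithium dienolate 3 (not isolated), via lithiated Michael adduct 4 (not isolated), via lithium enolate 5 (not isolated)
Conditions: LiN(iPr)2, THF, −78 °C; then 2, −78 → 25 °C; aq NH4Cl
Reagents that add atoms: none
Why: LiN(iPr)2 removes a proton of the α′-methyl group of 1 under kinetic control to give the cross-conjugated dienolate 3, whose terminal carbon adds to the β-carbon of 2 (C5′–C6′ bond), and the α-sulfonyl carbanion 4 then adds intramolecularly to the β,β-dimethyl enone terminus (C3′–C4′ bond) to give enolate 5, so the sequence is an anionic formal [4+2] annulation of a 2-oxido-1,3-diene. The closest known reaction type is the double Michael (Michael–Michael ring closure) reaction of kinetic enone enolates with acrylates, vinyl sulfones or nitroalkenes. Ring A closes in the second conjugate addition in the 6-endo-trig mode, the ring bond being made at the quaternary carbon C3′. The only new stereocentre, C4′ with the sulfonyl group, forms racemic and is of no consequence because it is flattened to the ketone in step 3 and reset by the catalyst in step 4. The step needs α′- instead of γ-deprotonation (hindered amide base, low temperature), conjugate instead of carbonyl attack (soft sulfone acceptor) and placement of the heteroatom-bearing carbon next to the gem-dimethyl carbon, which the polarity of the two partners fixes.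

Step 2
Reactants: 6 3,3-dimethyl-4-(phenylsulfonyl)cyclohexan-1-one
Product: 7 {[4-(methoxymethylidene)-2,2-dimethylcyclohexyl]sulfonyl}benzene (racemic; E/Z mixture)
Conditions: Ph3P(CH2OMe)Cl, KOtBu, THF, 0 °C; then 6, 0 → 25 °C
Reagents that add atoms: (methoxymethyl)triphenylphosphonium chloride, COC[P+](c1ccccc1)(c1ccccc1)c1ccccc1.[Cl-]
Why: Wittig methoxymethylenation of the unhindered ring ketone turns C1′ into a masked formyl-bearing carbon without touching the weakly acidic sulfonyl C–H, and the enol ether geometry is irrelevant because step 5 erases it.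

Step 3
Reactants: 7 {[4-(methoxymethylidene)-2,2-dimethylcyclohexyl]sulfonyl}benzene
Product: 9 4-(methoxymethylidene)-2,2-dimethylcyclohexan-1-one (E/Z mixture), via sulfonyl carbanion 8 (not isolated)
Conditions: n-BuLi, THF, −78 °C; then Me3SiOOSiMe3, −78 → 0 °C; aq NH4Cl
Reagents that add atoms: bis(trimethylsilyl) peroxide, C[Si](C)(C)OO[Si](C)(C)C
Why: Oxidative desulfonylation: deprotonation at C4′ gives carbanion 8, which attacks a peroxide oxygen, and the α-silyloxy sulfone expels benzenesulfinate to unveil the C4′ ketone while the enol ether shields C1′.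

Step 4
Reactants: 9 4-(methoxymethylidene)-2,2-dimethylcyclohexan-1-one
Product: 10 (1R)-4-(methoxymethylidene)-2,2-dimethylcyclohexan-1-ol (E/Z mixture)
Conditions: (S)-1-methyl-3,3-diphenyltetrahydro-1H,3H-pyrrolo[1,2-c][1,3,2]oxazaborole (10 mol %), catecholborane, toluene, −78 → −40 °C
Reagents that add atoms: none
Why: Corey–Bakshi–Shibata reduction: the oxazaborolidine distinguishes the quaternary C3′ side (large) from the C5′ methylene side (small) and delivers hydride to the face that should give the (R)-alcohol, the only stereocentre of 10.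

Step 5
Reactants: 10 (1R)-4-(methoxymethylidene)-2,2-dimethylcyclohexan-1-ol
Product: 11 (1R,4R)-4-hydroxy-3,3-dimethylcyclohexane-1-carbaldehyde
Conditions: 1 M HCl, THF, 25 °C; then K2CO3, MeOH, 25 °C
Reagents that add atoms: water, O
Why: Acid hydrolysis of the enol ether gives the aldehyde and base equilibration through the enolate places the formyl group equatorial and trans to the equatorial hydroxyl (an axial formyl group would be syn-diaxial to a methyl group on C3′), so C4′ fixes C1′ as (R) under thermodynamic control.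

Step 6
Reactants: 12 but-3-yn-1-ol
Product: 13 (but-3-yn-1-yloxy)(tert-butyl)diphenylsilane
Conditions: t-BuPh2SiCl, imidazole, DMF, 25 °C
Reagents that add atoms: tert-butyl(chloro)diphenylsilane, CC(C)(C)[Si](Cl)(c1ccccc1)c1ccccc1
Why: Silyl ether formation protects the primary alcohol as a robust, non-participating group for the organoaluminium, triflation, dianion and solvolysis steps.

Step 7
Reactants: 13 (but-3-yn-1-yloxy)(tert-butyl)diphenylsilane
Product: 15 (2E)-5-[(tert-butyldiphenylsilyl)oxy]-3-methylpent-2-en-1-ol, via alkenylalane 14 (not isolated)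
Conditions: AlMe3, Cp2ZrCl2 (20 mol %), CH2Cl2, 0 → 25 °C; then (CH2O)n, THF, 0 → 25 °C; aq HCl
Reagents that add atoms: trimethylaluminium, C[Al](C)C; paraformaldehyde (reacting as formaldehyde), C=O
Why: Negishi zirconium-catalysed carboalumination adds CH3 and Al syn across the terminal alkyne with methyl at the internal carbon, and hydroxymethylation of alkenylalane 14 with retention sets the E trisubstituted alkene that later defines the relative configuration of C3a and C4.

Step 8
Reactants: 15 (2E)-5-[(tert-butyldiphenylsilyl)oxy]-3-methylpent-2-en-1-ol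
Product: 16 (2S,3R)-2-bromo-5-[(tert-butyldiphenylsilyl)oxy]-3-chloro-3-methylpentan-1-ol
Conditions: N-bromosuccinimide, ClTi(OiPr)3, 2-[(3,5-di-tert-butyl-2-hydroxybenzylidene)amino]-3,3-dimethylbutan-1-ol (20 mol %; the ligand enantiomer that gives (2S,3R)-16), hexanes, −20 °C
Reagents that add atoms: N-bromosuccinimide, O=C1CCC(=O)N1Br; chlorotitanium triisopropoxide, CC(C)O[Ti](Cl)(OC(C)C)OC(C)C
Why: Titanium-mediated catalytic enantioselective bromochlorination of an allylic alcohol: the chiral titanium alkoxide directs bromonium formation to one alkene face and chloride opens it anti at the tertiary carbon, so 16 carries the future C4 bromide and a tertiary chloride as latent leaving group.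

Step 9
Reactants: 16 (2S,3R)-2-bromo-5-[(tert-butyldiphenylsilyl)oxy]-3-chloro-3-methylpentan-1-ol
Product: 17 (2S,3R)-2-bromo-5-[(tert-butyldiphenylsilyl)oxy]-3-chloro-3-methylpentyl trifluoromethanesulfonate
Conditions: (CF3SO2)2O, 2,6-lutidine, CH2Cl2, −78 °C
Reagents that add atoms: trifluoromethanesulfonic anhydride, O=S(=O)(OS(=O)(=O)C(F)(F)F)C(F)(F)F
Why: Triflation of the primary alcohol gives an electrophile reactive enough for substitution at −78 °C in spite of the β-bromine, and no stereocentre is touched.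

Step 10
Reactants: 17 (2S,3R)-2-bromo-5-[(tert-butyldiphenylsilyl)oxy]-3-chloro-3-methylpentyl trifluoromethanesulfonate; 18 methyl acetoacetate
Product: 20 methyl (6S,7R)-6-bromo-9-[(tert-butyldiphenylsilyl)oxy]-7-chloro-7-methyl-3-oxononanoate, via acetoacetate dianion 19 (not isolated)
Conditions: 18, NaH, THF, 0 °C; n-BuLi, 0 °C; then 17, −78 → −20 °C; aq NH4Cl
Reagents that add atoms: none
Why: Alkylation of the acetoacetate dianion 19 occurs at its more nucleophilic terminal carbon by SN2 displacement of the primary triflate, which at low temperature should outrun elimination and leaves both halogen-bearing stereocentres untouched.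

Step 11
Reactants: 20 methyl (6S,7R)-6-bromo-9-[(tert-butyldiphenylsilyl)oxy]-7-chloro-7-methyl-3-oxononanoate
Product: 22 methyl (1S,2S,3S)-3-bromo-2-{2-[(tert-butyldiphenylsilyl)oxy]ethyl}-2-methyl-6-oxocyclohexane-1-carboxylate, via bromonium ion 21 (not isolated)
Conditions: (CF3)2CHOH, 2,6-di-tert-butylpyridine, 0 → 25 °C
Reagents that add atoms: none
Why: Ionising solvolysis of the tertiary chloride with anchimeric assistance by the neighbouring bromine gives the configurationally defined bromonium ion 21, and the enol carbon of the β-keto ester opens it at the tertiary terminus through a chair transition state (6-endo closure of ring C, overall retention at C3a), which places bromine equatorial and methyl axial while the epimerisable ester-bearing carbon settles equatorial.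

Step 12
Reactants: 22 methyl (1S,2S,3S)-3-bromo-2-{2-[(tert-butyldiphenylsilyl)oxy]ethyl}-2-methyl-6-oxocyclohexane-1-carboxylate
Product: 24 (2R,3S,4S)-4-bromo-3-{2-[(tert-butyldiphenylsilyl)oxy]ethyl}-2-(hydroxymethyl)-3-methylcyclohexan-1-one, via sodium enolate 23 (not isolated)
Conditions: NaH, THF, 0 °C; then LiAlH4, 0 °C; aq KNaC4H4O6 (potassium sodium tartrate)
Reagents that add atoms: none
Why: Reduction of a β-keto ester through its enolate: deprotonation masks the ketone as enolate 23 so that hydride reduces only the ester, and protonation on work-up from the axial face away from the axial methyl group leaves the hydroxymethyl group equatorial, which is also the thermodynamic epimer.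

Step 13
Reactants: 24 (2R,3S,4S)-4-bromo-3-{2-[(tert-butyldiphenylsilyl)oxy]ethyl}-2-(hydroxymethyl)-3-methylcyclohexan-1-one
Product: 25 (1R,2R,3S,4S)-4-bromo-3-{2-[(tert-butyldiphenylsilyl)oxy]ethyl}-2-(hydroxymethyl)-1,3-dimethylcyclohexan-1-ol
Conditions: MeMgBr, CeCl3, THF, −78 → 0 °C
Reagents that add atoms: methylmagnesium bromide, C[Mg]Br
Why: Organocerium 1,2-addition to the enolisable β-hydroxy ketone: the axial trajectory is blocked by the syn-axial methyl group on C3a, so the methyl nucleophile enters equatorially and the tertiary hydroxyl at C7 becomes axial.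

Step 14
Reactants: 25 (1R,2R,3S,4S)-4-bromo-3-{2-[(tert-butyldiphenylsilyl)oxy]ethyl}-2-(hydroxymethyl)-1,3-dimethylcyclohexan-1-ol
Product: 26 (1R,2S,3S,4S)-4-bromo-3-{2-[(tert-butyldiphenylsilyl)oxy]ethyl}-1,3-dimethyl-2-{[(1-phenyl-1H-tetrazol-5-yl)sulfanyl]methyl}cyclohexan-1-ol
Conditions: 1-phenyl-1H-tetrazole-5-thiol, PPh3, diisopropyl azodicarboxylate, THF, 0 → 25 °C
Reagents that add atoms: 1-phenyl-1H-tetrazole-5-thiol, Sc1nnnn1-c1ccccc1
Why: Mitsunobu thioetherification is selective for the primary alcohol because the tertiary alcohol cannot form an oxyphosphonium ion that undergoes SN2 displacement.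

Step 15
Reactants: 26 (1R,2S,3S,4S)-4-bromo-3-{2-[(tert-butyldiphenylsilyl)oxy]ethyl}-1,3-dimethyl-2-{[(1-phenyl-1H-tetrazol-5-yl)sulfanyl]methyl}cyclohexan-1-ol
Product: 27 (1R,2S,3S,4S)-4-bromo-3-{2-[(tert-butyldiphenylsilyl)oxy]ethyl}-1,3-dimethyl-2-{[(1-phenyl-1H-tetrazol-5-yl)sulfonyl]methyl}cyclohexan-1-ol
Conditions: H2O2, (NH4)6Mo7O24·4H2O (10 mol %), EtOH, 25 °C
Reagents that add atoms: hydrogen peroxide, OO
Why: Molybdate-catalysed peroxide oxidation takes the sulfide to the sulfone without affecting the bromide, the silyl ether or the tertiary alcohol.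

Step 16
Reactants: 27 (1R,2S,3S,4S)-4-bromo-3-{2-[(tert-butyldiphenylsilyl)oxy]ethyl}-1,3-dimethyl-2-{[(1-phenyl-1H-tetrazol-5-yl)sulfonyl]methyl}cyclohexan-1-ol; 11 (1R,4R)-4-hydroxy-3,3-dimethylcyclohexane-1-carbaldehyde
Product: 28 (1R,2S,3S,4S)-4-bromo-3-{2-[(tert-butyldiphenylsilyl)oxy]ethyl}-2-{(E)-2-[(1R,4R)-4-hydroxy-3,3-dimethylcyclohexyl]ethenyl}-1,3-dimethylcyclohexan-1-ol
Conditions: KN(SiMe3)2 (1.05 equiv), 1,2-dimethoxyethane, −60 °C; then 11, −60 → 25 °C; aq NH4Cl
Reagents that add atoms: none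
Why: Julia–Kocienski olefination: the sulfonyl carbanion of 27 adds to aldehyde 11, Smiles rearrangement and loss of SO2 and the tetrazolone give the disubstituted alkene with E geometry (favoured for a branched aldehyde and a potassium base in an ether solvent), and both hydroxyl groups, being less acidic than the sulfonyl C–H, are carried free.

Step 17
Reactants: 28 (1R,2S,3S,4S)-4-bromo-3-{2-[(tert-butyldiphenylsilyl)oxy]ethyl}-2-{(E)-2-[(1R,4R)-4-hydroxy-3,3-dimethylcyclohexyl]ethenyl}-1,3-dimethylcyclohexan-1-ol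
Product: 29 (1R,2S,3S,4S)-4-bromo-2-{(E)-2-[(1R,4S)-4-bromo-3,3-dimethylcyclohexyl]ethenyl}-3-{2-[(tert-butyldiphenylsilyl)oxy]ethyl}-1,3-dimethylcyclohexan-1-ol
Conditions: CBr4, PPh3, 2,6-lutidine, toluene, 0 → 70 °C
Reagents that add atoms: carbon tetrabromide, BrC(Br)(Br)Br
Why: Appel bromination: the equatorial ring A alcohol is converted into its oxyphosphonium ion and displaced by bromide with inversion (SN2, axial entry) to give the (S)-bromide, while the hindered tertiary alcohol should not be activated.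

Step 18
Reactants: 29 (1R,2S,3S,4S)-4-bromo-2-{(E)-2-[(1R,4S)-4-bromo-3,3-dimethylcyclohexyl]ethenyl}-3-{2-[(tert-butyldiphenylsilyl)oxy]ethyl}-1,3-dimethylcyclohexan-1-ol
Product: 30 (1R,2S,3S,4S)-4-bromo-2-{(E)-2-[(1R,4S)-4-bromo-3,3-dimethylcyclohexyl]ethenyl}-3-(2-hydroxyethyl)-1,3-dimethylcyclohexan-1-ol
Conditions: HF·pyridine, THF, 0 → 25 °C
Reagents that add atoms: none
Why: Acidic fluoride cleaves the silyl ether without the basic conditions that could cause anti elimination of HBr from the axial bromide of ring A.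

Step 19
Reactants: 30 (1R,2S,3S,4S)-4-bromo-2-{(E)-2-[(1R,4S)-4-bromo-3,3-dimethylcyclohexyl]ethenyl}-3-(2-hydroxyethyl)-1,3-dimethylcyclohexan-1-ol
Product: 31 2-[(1S,2S,3R,6S)-6-bromo-2-{(E)-2-[(1R,4S)-4-bromo-3,3-dimethylcyclohexyl]ethenyl}-3-hydroxy-1,3-dimethylcyclohexyl]acetaldehyde
Conditions: Dess–Martin periodinane, NaHCO3, CH2Cl2, 0 → 25 °C
Reagents that add atoms: none
Why: Dess–Martin oxidation converts the primary alcohol into the aldehyde under buffered, non-epimerising conditions and leaves the tertiary alcohol untouched.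

Step 20
Reactants: 31 2-[(1S,2S,3R,6S)-6-bromo-2-{(E)-2-[(1R,4S)-4-bromo-3,3-dimethylcyclohexyl]ethenyl}-3-hydroxy-1,3-dimethylcyclohexyl]acetaldehyde
Product: 32 (1S,2R,3aS,4S,7R,7aS)-4-bromo-1-{(E)-[(4S)-4-bromo-3,3-dimethylcyclohexylidene]methyl}-3a,7-dimethyloctahydro-1H-indene-2,7-diol
Conditions: Me2AlCl (3.5 equiv), CH2Cl2, −78 → −20 °C; aq NaHCO3
Reagents that add atoms: none
Why: Intramolecular carbonyl-ene reaction: the aldehyde carbon bonds to C1 on the alkene face reached by its tether (trans ring fusion, side chain cis to H-7a) while the allylic hydrogen on C1′ is transferred suprafacially to oxygen through a compact bicyclic transition state, so the hydroxyl and alkenyl groups should end cis on ring B and the (R) configuration at C1′ should be translated into the E geometry of the new exocyclic alkene.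

Compound list
1 | mesityl oxide (4-methylpent-3-en-2-one) | CC(=O)C=C(C)C | starting material
2 | phenyl vinyl sulfone | C=CS(=O)(=O)c1ccccc1 | starting material
3 | lithium 4-methylpenta-1,3-dien-2-olate (kinetic dienolate of 1) | [Li]OC(=C)C=C(C)C | intermediate
4 | 1-lithio-6-methyl-1-(phenylsulfonyl)hept-5-en-4-one (Michael adduct carbanion) | [Li]C(CCC(=O)C=C(C)C)S(=O)(=O)c1ccccc1 | intermediate
5 | lithium 3,3-dimethyl-4-(phenylsulfonyl)cyclohex-1-en-1-olate | [Li]OC1=CC(C)(C)C(CC1)S(=O)(=O)c1ccccc1 | intermediate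
6 | 3,3-dimethyl-4-(phenylsulfonyl)cyclohexan-1-one (racemic) | O=C1CCC(S(=O)(=O)c2ccccc2)C(C)(C)C1 | intermediate
7 | {[4-(methoxymethylidene)-2,2-dimethylcyclohexyl]sulfonyl}benzene (racemic; E/Z mixture) | COC=C1CCC(S(=O)(=O)c2ccccc2)C(C)(C)C1 | intermediate
8 | α-lithio derivative of 7 (lithium at the sulfonyl-bearing carbon) | COC=C1CCC([Li])(S(=O)(=O)c2ccccc2)C(C)(C)C1 | intermediate
9 | 4-(methoxymethylidene)-2,2-dimethylcyclohexan-1-one (E/Z mixture) | COC=C1CCC(=O)C(C)(C)C1 | intermediate
10 | (1R)-4-(methoxymethylidene)-2,2-dimethylcyclohexan-1-ol (E/Z mixture) | COC=C1CC[C@@H](O)C(C)(C)C1 | intermediate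
11 | (1R,4R)-4-hydroxy-3,3-dimethylcyclohexane-1-carbaldehyde (trans, both groups equatorial) | O=C[C@H]1CC(C)(C)[C@H](O)CC1 | intermediate
12 | but-3-yn-1-ol | C#CCCO | starting material
13 | (but-3-yn-1-yloxy)(tert-butyl)diphenylsilane | C#CCCO[Si](c1ccccc1)(c1ccccc1)C(C)(C)C | intermediate
14 | {(1E)-4-[(tert-butyldiphenylsilyl)oxy]-2-methylbut-1-en-1-yl}dimethylalane | C[Al](C)/C=C(\C)CCO[Si](c1ccccc1)(c1ccccc1)C(C)(C)C | intermediate
15 | (2E)-5-[(tert-butyldiphenylsilyl)oxy]-3-methylpent-2-en-1-ol | OC/C=C(\C)CCO[Si](c1ccccc1)(c1ccccc1)C(C)(C)C | intermediate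
16 | (2S,3R)-2-bromo-5-[(tert-butyldiphenylsilyl)oxy]-3-chloro-3-methylpentan-1-ol | OC[C@H](Br)[C@](C)(Cl)CCO[Si](c1ccccc1)(c1ccccc1)C(C)(C)C | intermediate
17 | (2S,3R)-2-bromo-5-[(tert-butyldiphenylsilyl)oxy]-3-chloro-3-methylpentyl trifluoromethanesulfonate | FC(F)(F)S(=O)(=O)OC[C@H](Br)[C@](C)(Cl)CCO[Si](c1ccccc1)(c1ccccc1)C(C)(C)C | intermediate
18 | methyl acetoacetate | COC(=O)CC(C)=O | starting material
19 | sodium lithium dianion of methyl acetoacetate | [Li]CC(O[Na])=CC(=O)OC | intermediate
20 | methyl (6S,7R)-6-bromo-9-[(tert-butyldiphenylsilyl)oxy]-7-chloro-7-methyl-3-oxononanoate | COC(=O)CC(=O)CC[C@H](Br)[C@](C)(Cl)CCO[Si](c1ccccc1)(c1ccccc1)C(C)(C)C | intermediate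
21 | bromonium chloride from 20 (bromine bridging C6 and C7 of the chain) | COC(=O)CC(=O)CC[C@@H]1[Br+][C@@]1(C)CCO[Si](c1ccccc1)(c1ccccc1)C(C)(C)C.[Cl-] | intermediate
22 | methyl (1S,2S,3S)-3-bromo-2-{2-[(tert-butyldiphenylsilyl)oxy]ethyl}-2-methyl-6-oxocyclohexane-1-carboxylate (Br and ester equatorial, methyl axial) | CC(C)(C)[Si](c1ccccc1)(c1ccccc1)OCC[C@]1(C)[C@@H](Br)CCC(=O)[C@H]1C(=O)OC | intermediate
23 | sodium enolate of 22 | CC(C)(C)[Si](c1ccccc1)(c1ccccc1)OCC[C@]1(C)[C@@H](Br)CCC(O[Na])=C1C(=O)OC | intermediate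
24 | (2R,3S,4S)-4-bromo-3-{2-[(tert-butyldiphenylsilyl)oxy]ethyl}-2-(hydroxymethyl)-3-methylcyclohexan-1-one | CC(C)(C)[Si](c1ccccc1)(c1ccccc1)OCC[C@]1(C)[C@@H](Br)CCC(=O)[C@H]1CO | intermediate
25 | (1R,2R,3S,4S)-4-bromo-3-{2-[(tert-butyldiphenylsilyl)oxy]ethyl}-2-(hydroxymethyl)-1,3-dimethylcyclohexan-1-ol (tertiary OH axial) | CC(C)(C)[Si](c1ccccc1)(c1ccccc1)OCC[C@]1(C)[C@@H](Br)CC[C@@](C)(O)[C@H]1CO | intermediate
26 | (1R,2S,3S,4S)-4-bromo-3-{2-[(tert-butyldiphenylsilyl)oxy]ethyl}-1,3-dimethyl-2-{[(1-phenyl-1H-tetrazol-5-yl)sulfanyl]methyl}cyclohexan-1-ol | CC(C)(C)[Si](c1ccccc1)(c1ccccc1)OCC[C@]1(C)[C@@H](Br)CC[C@@](C)(O)[C@H]1CSc1nnnn1-c1ccccc1 | intermediate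
27 | (1R,2S,3S,4S)-4-bromo-3-{2-[(tert-butyldiphenylsilyl)oxy]ethyl}-1,3-dimethyl-2-{[(1-phenyl-1H-tetrazol-5-yl)sulfonyl]methyl}cyclohexan-1-ol | CC(C)(C)[Si](c1ccccc1)(c1ccccc1)OCC[C@]1(C)[C@@H](Br)CC[C@@](C)(O)[C@H]1CS(=O)(=O)c1nnnn1-c1ccccc1 | intermediate
28 | (1R,2S,3S,4S)-4-bromo-3-{2-[(tert-butyldiphenylsilyl)oxy]ethyl}-2-{(E)-2-[(1R,4R)-4-hydroxy-3,3-dimethylcyclohexyl]ethenyl}-1,3-dimethylcyclohexan-1-ol | CC(C)(C)[Si](c1ccccc1)(c1ccccc1)OCC[C@]1(C)[C@@H](Br)CC[C@@](C)(O)[C@H]1/C=C/[C@H]1CC(C)(C)[C@H](O)CC1 | intermediate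
29 | (1R,2S,3S,4S)-4-bromo-2-{(E)-2-[(1R,4S)-4-bromo-3,3-dimethylcyclohexyl]ethenyl}-3-{2-[(tert-butyldiphenylsilyl)oxy]ethyl}-1,3-dimethylcyclohexan-1-ol (ring A bromide cis to the vinyl group) | CC(C)(C)[Si](c1ccccc1)(c1ccccc1)OCC[C@]1(C)[C@@H](Br)CC[C@@](C)(O)[C@H]1/C=C/[C@H]1CC(C)(C)[C@@H](Br)CC1 | intermediate
30 | (1R,2S,3S,4S)-4-bromo-2-{(E)-2-[(1R,4S)-4-bromo-3,3-dimethylcyclohexyl]ethenyl}-3-(2-hydroxyethyl)-1,3-dimethylcyclohexan-1-ol | OCC[C@]1(C)[C@@H](Br)CC[C@@](C)(O)[C@H]1/C=C/[C@H]1CC(C)(C)[C@@H](Br)CC1 | intermediate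
31 | 2-[(1S,2S,3R,6S)-6-bromo-2-{(E)-2-[(1R,4S)-4-bromo-3,3-dimethylcyclohexyl]ethenyl}-3-hydroxy-1,3-dimethylcyclohexyl]acetaldehyde | O=CC[C@]1(C)[C@@H](Br)CC[C@@](C)(O)[C@H]1/C=C/[C@H]1CC(C)(C)[C@@H](Br)CC1 | intermediate
32 | (1S,2R,3aS,4S,7R,7aS)-4-bromo-1-{(E)-[(4S)-4-bromo-3,3-dimethylcyclohexylidene]methyl}-3a,7-dimethyloctahydro-1H-indene-2,7-diol | CC1(C)C/C(=C/[C@@H]2[C@H](O)C[C@]3(C)[C@@H](Br)CC[C@@](C)(O)[C@@H]23)CC[C@@H]1Br | target

Total step count: 20. Longest linear sequence: 15 steps (steps 6–20, from but-3-yn-1-ol); the ring A branch (steps 1–5) joins in step 16.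

Steps most likely to fail

Step 20 (carbonyl-ene closure of ring B). Me2AlCl may ionise or eliminate the axial secondary bromide of ring A, and the cyclization may run stepwise through a cation with hydride shift. Either process would erode the transfer of chirality into the alkene geometry or give endocyclic alkene isomers. The fallback closes ring B before ring A is brominated and without any Lewis acid. It sets out from 28 and comes back at 32. HF·pyridine removes the silyl group to give triol F1. 2,2,6,6-Tetramethylpiperidin-1-oxyl with PhI(OAc)2 oxidises only the primary alcohol to hydroxy aldehyde F2. Heating in toluene (170 °C, sealed tube) should effect the uncatalysed, concerted ene cyclization to ene triol F3. t-BuMe2SiCl and imidazole silylate the less hindered cyclopentanol to silyl ether F4. CBr4/PPh3 inverts the ring A alcohol to bromide F5, and HF·pyridine then gives 32.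

Step 17 (Appel inversion at C4′). The neopentyl-type secondary centre resists backside displacement, so elimination to the cyclohexene, methyl migration or dehydration of the free tertiary alcohol may outrun substitution. The fallback moves the bromination to the monocyclic fragment and uses sulfonate displacement. It sets out from 11 and comes back at 29. HC(OMe)3 with pyridinium p-toluenesulfonate in MeOH gives dimethyl acetal F6. (CF3SO2)2O and pyridine at −40 °C give triflate F7. Bu4NBr displaces it with inversion to bromo acetal F8. Aqueous oxalic acid in THF frees bromo aldehyde F9, which enters the Julia–Kocienski olefination with 27 under the conditions of step 16 to give 29.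

Step 11 (bromonium cyclization onto the β-keto ester). The ketone oxygen may cyclize instead of the enol carbon, the bromonium ion may be captured by solvent or lose a proton, and configuration may leak if it opens to a free tertiary cation. The fallback fixes the nucleophile as its methyl enol ether so that only carbon can attack. It sets out from 20 and comes back at 22. HC(OMe)3 with a trace of H2SO4 in MeOH gives β-methoxy acrylate F10. Solvolysis in (CF3)2CHOH as in step 11 gives cyclic enol ether F11, and aqueous HCl in THF hydrolyses it to 22.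

Further compounds
F1 | step 20 | (1R,2S,3S,4S)-4-bromo-3-(2-hydroxyethyl)-2-{(E)-2-[(1R,4R)-4-hydroxy-3,3-dimethylcyclohexyl]ethenyl}-1,3-dimethylcyclohexan-1-ol | OCC[C@]1(C)[C@@H](Br)CC[C@@](C)(O)[C@H]1/C=C/[C@H]1CC(C)(C)[C@H](O)CC1
F2 | step 20 | 2-[(1S,2S,3R,6S)-6-bromo-3-hydroxy-2-{(E)-2-[(1R,4R)-4-hydroxy-3,3-dimethylcyclohexyl]ethenyl}-1,3-dimethylcyclohexyl]acetaldehyde | O=CC[C@]1(C)[C@@H](Br)CC[C@@](C)(O)[C@H]1/C=C/[C@H]1CC(C)(C)[C@H](O)CC1
F3 | step 20 | (1S,2R,3aS,4S,7R,7aS)-4-bromo-1-{(E)-[(4R)-4-hydroxy-3,3-dimethylcyclohexylidene]methyl}-3a,7-dimethyloctahydro-1H-indene-2,7-diol | CC1(C)C/C(=C/[C@@H]2[C@H](O)C[C@]3(C)[C@@H](Br)CC[C@@](C)(O)[C@@H]23)CC[C@H]1O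
F4 | step 20 | 2-O-(tert-butyldimethylsilyl) ether of F3 | CC1(C)C/C(=C/[C@@H]2[C@H](O[Si](C)(C)C(C)(C)C)C[C@]3(C)[C@@H](Br)CC[C@@](C)(O)[C@@H]23)CC[C@H]1O
F5 | step 20 | 2-O-(tert-butyldimethylsilyl) ether of 32 | CC1(C)C/C(=C/[C@@H]2[C@H](O[Si](C)(C)C(C)(C)C)C[C@]3(C)[C@@H](Br)CC[C@@](C)(O)[C@@H]23)CC[C@@H]1Br
F6 | step 17 | (1R,4R)-4-(dimethoxymethyl)-2,2-dimethylcyclohexan-1-ol | COC(OC)[C@H]1CC(C)(C)[C@H](O)CC1
F7 | step 17 | (1R,4R)-4-(dimethoxymethyl)-2,2-dimethylcyclohexyl trifluoromethanesulfonate | COC(OC)[C@H]1CC(C)(C)[C@H](OS(=O)(=O)C(F)(F)F)CC1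
F8 | step 17 | (1S,4R)-1-bromo-4-(dimethoxymethyl)-2,2-dimethylcyclohexane | COC(OC)[C@H]1CC(C)(C)[C@@H](Br)CC1
F9 | step 17 | (1R,4S)-4-bromo-3,3-dimethylcyclohexane-1-carbaldehyde | O=C[C@H]1CC(C)(C)[C@@H](Br)CC1
F10 | step 11 | methyl (6S,7R)-6-bromo-9-[(tert-butyldiphenylsilyl)oxy]-7-chloro-3-methoxy-7-methylnon-2-enoate | COC(=O)C=C(OC)CC[C@H](Br)[C@](C)(Cl)CCO[Si](c1ccccc1)(c1ccccc1)C(C)(C)C
F11 | step 11 | methyl (5S,6S)-5-bromo-6-{2-[(tert-butyldiphenylsilyl)oxy]ethyl}-2-methoxy-6-methylcyclohex-1-ene-1-carboxylate | CC(C)(C)[Si](c1ccccc1)(c1ccccc1)OCC[C@]1(C)[C@@H](Br)CCC(OC)=C1C(=O)OC
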